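**Assumption:** the target is natural (2R,3′E,7′E)‑α‑tocotrienol (CIP analysis of the SMILES gives 2R, both internal alkenes E). (S)‑Trolox and (2E,6E)‑farnesyl bromide are taken as commercially available in enantio‑/isomerically pure form.

## Retrosynthetic overview

1. No ring is built: the chroman ring and the quaternary C2 stereocentre are bought as (S)‑Trolox. It has the target's spatial arrangement; the S→R label change is only a CIP priority switch.
2. Key disconnection is C1′–C2′: a chroman‑2‑ylmethyl triflate (electrophile) plus α‑lithiated (E,E)‑farnesyl phenyl sulfone (nucleophile), which brings all three alkenes with their geometry.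
3. The phenol is masked as an allyl ether, so one Pd(0)/hydride operation at the end removes both the allylic sulfone and the O‑allyl group.

## Route

**Step 1**
Reactants: 1, (S)‑Trolox [(2S)‑6‑hydroxy‑2,5,7,8‑tetramethylchroman‑2‑carboxylic acid]
Product: 2, (2S)‑2‑(hydroxymethyl)‑2,5,7,8‑tetramethylchroman‑6‑ol
Conditions: LiAlH4 (3 equiv), THF, 0 °C → reflux, N2; Rochelle salt/dilute HCl work‑up
Reagents that add atoms: none
Why: Hydride reduction of the carboxylic acid to the primary alcohol; the quaternary C2 centre cannot epimerise.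

**Step 2**
Reactants: 2, (2S)‑2‑(hydroxymethyl)‑2,5,7,8‑tetramethylchroman‑6‑ol
Product: 3, [(2S)‑6‑(allyloxy)‑2,5,7,8‑tetramethylchroman‑2‑yl]methanol
Conditions: allyl bromide (1.1 equiv), K2CO3, DMF, rt, N2
Reagents that add atoms: allyl bromide, C=CCBr
Why: Williamson etherification; K2CO3 deprotonates only the phenol (pKa ≈ 11 vs ≈ 16 for the alcohol), so only the phenol is O‑allylated.

**Step 3**
Reactants: 3, [(2S)‑6‑(allyloxy)‑2,5,7,8‑tetramethylchroman‑2‑yl]methanol
Product: 4, [(2S)‑6‑(allyloxy)‑2,5,7,8‑tetramethylchroman‑2‑yl]methyl trifluoromethanesulfonate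
Conditions: Tf2O, pyridine, CH2Cl2, −20 → 0 °C; quick cold aqueous work‑up, used crude
Reagents that add atoms: triflic anhydride, O=S(=O)(OS(=O)(=O)C(F)(F)F)C(F)(F)F
Why: O‑sulfonylation gives a leaving group reactive enough for SN2 at a neopentyl‑type carbon; the fully substituted arene and the allyl ether are inert.

**Step 4**
Reactants: 5, (2E,6E)‑farnesyl bromide
Product: 6, (2E,6E)‑farnesyl phenyl sulfone {[(2E,6E)‑3,7,11‑trimethyldodeca‑2,6,10‑trien‑1‑yl]sulfonylbenzene}
Conditions: PhSO2Na, DMF, rt
Reagents that add atoms: sodium benzenesulfinate, [Na+].[O-]S(=O)c1ccccc1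
Why: SN2 S‑alkylation of sulfinate by a primary allylic bromide, with the E,E geometry untouched.

**Step 5**
Reactants: 6, (2E,6E)‑farnesyl phenyl sulfone (1.4 equiv); 4, the chromanylmethyl triflate
Product: 7, (2S)‑6‑(allyloxy)‑2,5,7,8‑tetramethyl‑2‑[(3E,7E)‑4,8,12‑trimethyl‑2‑(phenylsulfonyl)trideca‑3,7,11‑trien‑1‑yl]chroman, ~1:1 mixture of epimers at the sulfone carbon C2′
Conditions: 6, n‑BuLi, THF/HMPA (4:1), −78 °C; then 4, −78 → −20 °C
Reagents that add atoms: none beyond 4 and 6
Why: α‑Alkylation of the lithiated allylic sulfone by SN2 on the primary triflate forms C1′–C2′; the new C2′ centre is uncontrolled but is erased in step 6, and C2 is not a reacting centre.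

**Step 6**
Reactants: 7, the coupled allylic sulfone
Product: 8, (R)‑α‑tocotrienol [(2R)‑2,5,7,8‑tetramethyl‑2‑[(3E,7E)‑4,8,12‑trimethyltrideca‑3,7,11‑trien‑1‑yl]chroman‑6‑ol], the target
Conditions: PdCl2(dppp) (10 mol %), LiBHEt3 (5–6 equiv), THF, 0 °C → rt, Ar; aq NH4Cl work‑up under Ar
Reagents that add atoms: none
Why: Pd‑catalysed hydride desulfonylation (Inomata–Kotake type) delivers hydride to the less substituted C2′ terminus of the π‑allyl, keeping the 3′E trisubstituted alkene. The same Pd(0)/hydride system should also cleave the aryl allyl ether via π‑allyl‑Pd to give the free phenol (this combination is proposed by analogy, not a known one‑pot).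

Stereochemistry summary: C2 comes from 1 and is never a reacting centre. Its descriptor is S in 1–4 and 7 and R in 8 only because the side chain drops below ring C3 in CIP priority. The 3′E and 7′E alkenes come from 5.

## Compound list

1 | (S)‑Trolox | OC(=O)[C@]1(C)CCc2c(C)c(O)c(C)c(C)c2O1 | starting material
2 | (2S)‑2‑(hydroxymethyl)‑2,5,7,8‑tetramethylchroman‑6‑ol | OC[C@]1(C)CCc2c(C)c(O)c(C)c(C)c2O1 | intermediate
3 | [(2S)‑6‑(allyloxy)‑2,5,7,8‑tetramethylchroman‑2‑yl]methanol | OC[C@]1(C)CCc2c(C)c(OCC=C)c(C)c(C)c2O1 | intermediate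
4 | [(2S)‑6‑(allyloxy)‑2,5,7,8‑tetramethylchroman‑2‑yl]methyl triflate | FC(F)(F)S(=O)(=O)OC[C@]1(C)CCc2c(C)c(OCC=C)c(C)c(C)c2O1 | intermediate
5 | (2E,6E)‑farnesyl bromide | CC(C)=CCC/C(C)=C/CC/C(C)=C/CBr | starting material
6 | (2E,6E)‑farnesyl phenyl sulfone | CC(C)=CCC/C(C)=C/CC/C(C)=C/CS(=O)(=O)c1ccccc1 | intermediate
7 | (2S)‑6‑(allyloxy)‑2,5,7,8‑tetramethyl‑2‑[(3E,7E)‑4,8,12‑trimethyl‑2‑(phenylsulfonyl)trideca‑3,7,11‑trien‑1‑yl]chroman (C2′ epimer mixture) | CC(C)=CCC/C(C)=C/CC/C(C)=C/C(C[C@]1(C)CCc2c(C)c(OCC=C)c(C)c(C)c2O1)S(=O)(=O)c1ccccc1 | intermediate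
8 | (2R,3′E,7′E)‑α‑tocotrienol | CC(C)=CCC/C(C)=C/CC/C(C)=C/CC[C@]1(C)CCc2c(C)c(O)c(C)c(C)c2O1 | target

## Totals

Total steps: 6. Longest linear sequence: 5 (steps 1 → 2 → 3 → 5 → 6); step 4 is a one‑step side branch.

## Steps most likely to fail, with fallbacks

1. **Step 5 (sulfone anion SN2 on the neopentyl‑type triflate).** Risks are slow displacement, triflate decomposition and γ‑alkylation. Fallback: form C2′–C3′ instead. Oxidise 3 to the aldehyde, methylenate (Wittig) to the (S)‑2‑vinylchroman, hydroborate with 9‑BBN, and run a B‑alkyl Suzuki coupling with (1E,5E)‑1‑iodo‑2,6,10‑trimethylundeca‑1,5,9‑triene. The iodide comes from Zr‑catalysed carboalumination/iodination of (E)‑6,10‑dimethylundeca‑5,9‑dien‑1‑yne. No sulfone is involved.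

2. **Step 6 (one‑pot desulfonylation and deallylation).** Risks are incomplete O‑allyl cleavage, hydride delivery to the wrong allyl terminus (Δ2′ isomer) and E/Z erosion. Fallback: change the protecting‑group strategy to a phenol TBS ether, made by esterifying 1, silylating, then reducing with LiAlH4. Then run two separate end‑game steps: Pd/LiBHEt3 desulfonylation, then TBAF/AcOH desilylation.

3. **Step 3 (formation and handling of triflate 4).** Risks are ionisation or rearrangement assisted by the ring oxygen, and hydrolysis on work‑up. Fallback: avoid an sp3 electrophile. Oxidise 3 to the aldehyde and do a Julia–Kocienski olefination with homofarnesyl 1‑phenyltetrazol‑5‑yl sulfone. Then reduce the new 1,2‑disubstituted C1′=C2′ alkene chemoselectively with diimide (TsNHNH2/NaOAc), which spares the trisubstituted alkenes. Finish with Pd(PPh3)4/morpholine deallylation.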